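The earlier runs and the new flask were generated by integration from invented constants; the scatter is artificial.

**The decision.** If I am to choose what to do to the violet flask at the hour, I must first know whether the wait is long or short against the time target takes to recover from a disturbance.

| flask | starting material | partner | temperature | remark | time |
|---|---|---|---|---|---|
| violet | 0.20 M | 1.5 equiv | 60 °C | the very flask that is asked about, followed so far |  |
| amber | 0.13 M | 1.5 equiv | 45 °C | run made earlier |  |
| flask | 0.20 M | 1.50 equiv | 60 °C |  | 1.0 h |

| run | time / min | target / % |
|---|---|---|
| violet | 8.00 | 18.6 |
| violet | 15.0 | 12.1 |
| violet | 25.0 | 10.4 |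
| violet | 30.0 | 10.7 |
| violet | 40.0 | 9.8 |
| violet | 50.0 | 11.4 |
| amber | 3.00 | 0 |
| amber | 6.00 | 0 |
| amber | 10.0 | 1.3 |
| amber | 15.0 | 2.8 |
| amber | 25.0 | 2.7 |
| amber | 40.0 | 17.4 |

(standard deviation of a reading: 1 percentage point)

1. target, in percent of the starting material first charged, at 1.0 h
2. what to do for the largest gain in target; "none" if nothing gains more than 2 percentage points (elm / birch / maple / oak / none)
3. target present, with what was taken out counted in, in percent of the starting material first charged, after elm
4. target present, with what was taken out counted in, in percent of the starting material first charged, after maple

- elm: at 1.0 h add partner, 50.0% of the amount charged, then wait 20 min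
- birch: change nothing and wait 20 min more
- maple: at 1.0 h raise the temperature by 20 K, then wait 20 min
- oak: at 1.0 h take out 90% of the target then present, then wait 20 min

- percent here means starting material units held: one side product counts as two
- target taken out counts as made
- steps that have been proposed: starting material + partner + target -> 2 target; starting material + partner -> target; starting material + target -> side product; target <-> isomer of the product
- additions bring no volume worth counting

**Reading violet.** Target in the violet run reads 18.6% at 8.00 min, then falls to a level: the last four readings average 10.6%. I read that fall as target relaxing towards isomer of the product, a level under thermodynamic control. The excess over the level goes from 8 percentage points to 1.5 points between the first two readings. That gives the relaxation half-life τ, the time in which this excess halves, as 2.92 min. It is rough: each reading carries a scatter of 1 point.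

**My count.** The wait holds n = 6.84 half-lives, because τ is shorter than the wait. A disturbance keeps hardly any of itself. So I expect 10.6% at the hour, and both oak and maple reach their new levels inside the wait. The amber run is still climbing at 40.0 min, reading 17.4%, so it shows no level and the size of maple's shift stays unread. My count does not rank the two.

**The forecast.** It gives 10.6%, chooses oak, and puts elm at 10.6% and maple at 10.8%. On maple it says: “only shifts the equilibrium slightly, by an unknown amount”.

**The result.** The violet flask gives 10.7% at 1.0 h. The best choice is maple, reaching 23.5%, a gain of 13 points against 8.4 points for oak; elm gives 10.7%.

    starting material + partner + target → 2 target (k = 0.510 M⁻² s⁻¹, Ea = 46.0 kJ mol⁻¹)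
    starting material + partner → target (k = 1.70 × 10⁻⁵ M⁻¹ s⁻¹, Ea = 97.0 kJ mol⁻¹)
    starting material + target → side product (k = 0.00960 M⁻¹ s⁻¹, Ea = 69.0 kJ mol⁻¹)
    target ⇌ isomer of the product (K = 6.70, k = 0.0110 s⁻¹, Ea = 103 kJ mol⁻¹, ΔH = −48.0 kJ mol⁻¹)
    (constants at 60 °C)

**The comparison.** At 7.81 min the violet flask uses target in the forward step to isomer of the product 11 times as fast as in the loss to side product; the hour is 20.5 times the τ I read off the scattered readings, and at 1.0 h the violet flask holds 10.7% target beside 71.5% isomer of the product. The neighbour flask at 75 °C, over the same hour, holds 18.3% target beside 58.0% isomer of the product, 3.17 to one against 6.68 to one in the violet flask.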